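The constants stand for no real mixture.

The target cannot pass 75.0 % of the substrate charged, because each target costs two reagent and the flask holds 0.0750 M of reagent against 0.050 M of substrate.

    substrate + intermediate B → side product B (k1 = 0.146 M⁻¹ s⁻¹)
    reagent + intermediate A → target (k2 = 0.223 M⁻¹ s⁻¹)
    substrate + reagent ⇌ intermediate A (K3 = 40 M⁻¹, k3 = 0.162 M⁻¹ s⁻¹)
    capture agent + intermediate A → trapped intermediate (k4 = 0.106 M⁻¹ s⁻¹)
    substrate ⇌ intermediate B (K5 = 2.09, k5 = 0.148 s⁻¹)
    substrate + reagent → side product A (k6 = 0.137 M⁻¹ s⁻¹)

substrate 0.050 M; reagent 0.0750 M; capture agent 0.0500 M; time 2.5 min

- a species is counted by the substrate in it: one side product B counts as two
- the reaction counts as stopped when no species that holds the substrate changes by six tenths of a point or more over the second half of the time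
- run time (flask): 2.5 min

- which holds at 2.5 min: what has brought the reaction to rest, or that it has not come to rest (the reagent has run out first / all of the substrate has reacted / forward and back rates have come level / it is still moving)
- the target standing at 2.5 min, as a percentage of the substrate charged
- the intermediate B standing at 2.5 min, as a percentage of the substrate charged
- the side product A standing at 2.5 min, as a percentage of the substrate charged
- amount of target if the flask were left three thousand times as long, in percent of the substrate charged

On paper, reagent is the limiting reagent for the target, whose cap lies below the substrate charge, so the books are kept in reagent.

The first entry is paid by each substrate that meets reagent: one reagent, whichever way it goes. The two forward rates carry the same two concentrations, so the forward making of intermediate A stays 1.2 times the loss to side product A. That sends 54.2 % of this traffic to intermediate A.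

The second entry depends on what intermediate A meets. At the charged amounts, its half-life against reagent is 0.69 min, and against capture agent 2.18 min. At the charge, the capture split is 3.16: the rate from intermediate A into target over the rate into trapped intermediate, at the amounts of reagent and capture agent then standing.

So 75.9 % of intermediate A pays a second reagent. Target is then 41.1 % of the substrate passing, and the price is 141 % reagent per substrate.

The books close here. The full substrate charge at that price needs 0.0706 M, which on this reckoning leaves 0.00440 M of reagent, and substrate lost to side product B pays none. This reckoning ignores the back step of intermediate A and gives no time course. Still, the run lasts 1.58 half-lives of intermediate B against substrate, taken at the charge, which is fewer than two, so this reckoning commits to a flask still moving, with reagent left.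

The forecast says it is still moving, with target 13.1 %, intermediate B 24 %, side product A 24.2 %, and 24.5 % of target after the long wait. Its grounds are: “Everything is still changing, and reagent remains”.

The result: it is still moving, with target 12.8 %, intermediate B 24.8 %, side product A 23.7 %, and 24.5 % of target after the long wait, so the forecast holds on each. Read at 1.89 min or 3.35 min instead, the intermediate B of this flask stands 5 points from its present value. At 2.50 min, reagent stands at 59.8 % of its charge and capture agent at 94.7 % of its charge, so the split has fallen to 1.99. Target over trapped intermediate reads 2.39, below the split at the charge and above the split at that time.

A neighbour flask charged with 0.12 M of substrate keeps the same reagent and capture agent charges, so its split starts at 3.16. With reagent at 33.5 % of its charge and capture agent at 89.4 % of its charge at 2.50 min, the split of that neighbour ends at 1.18. Target over trapped intermediate in that neighbour reads 1.76, below its starting split and above its final one.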